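**Strategy.** Everything rests on the C3–C4 bond of ring A. The feature exploited is the gem-dimethyl carbon C4 lying between the oxygenated C3 and the ring-fusion carbon C5: an isopropenyl group on C5, taken from (R)-carvone, is a latent tertiary C4 radical. Iron-hydride hydrogen-atom transfer generates this radical, which adds 6-exo to a C3 aldehyde on a propanal arm at C10; one operation closes ring A as the trans-decalin and creates quaternary C4 and the 3β-carbinol. The precursor is a monocyclic keto aldehyde, a 6,6-dialkylated carvone carrying ring B with C5 and C10 set. C9 is finished later by α-face epoxidation of a C9 methylene, ylide homologation and a B-alkyl Suzuki coupling with a bromobutenolide.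

Key step: step 4

Remark on the chemistry: the target is read as 3β-acetoxy-9α-hydroxy-labd-13-en-15,16-olide with the C8 methyl α (3S,5S,8R,9R,10S; trans-decalin, C10 methyl β; lactone carbonyl C15 conjugated with C13=C14, OCH2 at C16). Labdane numbering and α/β (β = face of the C10 methyl) are used for the bicyclic compounds, carvone numbering for the monocyclic ones.

**Step 1**
Reactants: 1 (R)-(−)-carvone
Product: 3 trans-6-methylcarvone, via carvone lithium enolate 2 (not isolated)
Conditions: LiN(i-Pr)2, THF, −78 °C; then MeI, −78 to 0 °C
Reagents that add atoms: iodomethane, CI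
Why: Enolate alkylation: LiN(i-Pr)2 deprotonates carvone kinetically at C6 (α′) and the cross-conjugated enolate is C-methylated, the new C6 centre being of no consequence because it is planarised again in step 2.

**Step 2**
Reactants: 3 trans-6-methylcarvone (its C6 epimer reacts identically)
Product: 5 6-allyl-6-methylcarvone (allyl trans to isopropenyl), via 6-methylcarvone lithium enolate 4 (not isolated)
Conditions: LiN(i-Pr)2, THF, −78 °C; then allyl bromide, DMPU, −78 °C to rt
Reagents that add atoms: allyl bromide, C=CCBr
Why: Second enolate alkylation: the tetrasubstituted α′-enolate is attacked by allyl bromide on the face anti to the adjacent C5 isopropenyl group, so the allyl group ends trans and the methyl cis to isopropenyl, which is the relative configuration of C10 and C5 in the target.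

**Step 3**
Reactants: 5 6-allyl-6-methylcarvone
Product: 6 keto aldehyde 3-[(1S,6S)-1,3-dimethyl-2-oxo-6-(prop-1-en-2-yl)cyclohex-3-en-1-yl]propanal
Conditions: PdCl2(PhCN)2 (cat.), CuCl2·2H2O (cat.), AgNO2 (cat.), O2 (1 atm), t-BuOH/MeNO2, rt
Reagents that add atoms: dioxygen, O=O
Why: Nitrite-modified aldehyde-selective (anti-Markovnikov) Wacker oxidation acts on the monosubstituted allyl alkene, whereas the 1,1-disubstituted isopropenyl and the trisubstituted enone alkenes are poor substrates for Wacker chemistry; no stereocentre is involved.

**Step 4**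
Reactants: 6 keto aldehyde
Product: 7 3β-hydroxy-4,4,8,10β-tetramethyl-trans-decal-7-en-9-one
Conditions: Fe(acac)3 (cat.), PhSiH3, EtOH, 60 °C, high dilution
Reagents that add atoms: none
Why: Fe(acac)3 and PhSiH3 form an iron hydride that transfers a hydrogen atom to the CH2 terminus of the electron-rich isopropenyl group (Markovnikov MHAT), and the resulting tertiary C4 radical adds to the aldehyde carbon C3, after which the alkoxy radical is reduced by divalent iron and protonated by ethanol. The closest known reaction types are the iron-hydride HAT-triggered radical cyclisation of alkene-tethered ketones and the iron-catalysed radical addition of unactivated alkenes to aldehydes. Ring A closes in the 6-exo-trig mode onto the C=O group through a chair transition state, and the trans ring fusion follows from the trans arrangement of the C5 and C10 arms set in step 2. The new stereocentre C3 is controlled by that chair: the carbonyl oxygen sits pseudo-equatorial (β), and because addition to C=O is reversible through β-scission, the more stable equatorial 3β-alkoxy radical should be the one that is trapped. The step needs hydrogen-atom transfer to the 1,1-disubstituted alkene rather than to the enone (secured by the electron-poor, trisubstituted character of C7=C8, which the C4 radical also cannot reach without forming a four-membered ring) and cyclisation faster than reduction of the radical to isopropyl (secured by high dilution and the fast 6-exo addition to an aldehyde).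

**Step 5**
Reactants: 7 3β-hydroxy enone
Product: 9 3β-hydroxy-8α-methyl-trans-decal-9-one, via 8β-methyl ketone 8 (not isolated)
Conditions: H2 (1 atm), 10% Pd/C, EtOAc, rt; filter; then NaOMe (cat.), MeOH, rt
Reagents that add atoms: none
Why: Catalytic hydrogenation saturates the enone C7=C8, the only alkene left, and methoxide-mediated epimerisation then places the C8 methyl equatorial (α), since the axial 8β-methyl suffers a 1,3-diaxial contact with the C10 methyl.

**Step 6**
Reactants: 9 3β-hydroxy-8α-methyl-trans-decal-9-one
Product: 10 3β-hydroxy-8α-methyl-9-methylene-trans-decalin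
Conditions: Ph3PCH3Br (excess), KOt-Bu, toluene, 90 °C
Reagents that add atoms: methyltriphenylphosphonium bromide, C[P+](c1ccccc1)(c1ccccc1)c1ccccc1.[Br-]
Why: Wittig methylenation under the KOt-Bu/hot toluene conditions that serve for hindered ketones; C8 stays α because any enolisation returns to the strongly favoured equatorial epimer before olefination.

**Step 7**
Reactants: 10 9-methylene compound
Product: 11 9α,11-epoxide (spiro-oxirane, oxygen α, C11 β)
Conditions: m-CPBA, NaHCO3 (buffer), CH2Cl2, 0 °C
Reagents that add atoms: m-CPBA (3-chloroperoxybenzoic acid), OOC(=O)c1cccc(Cl)c1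
Why: Prilezhaev epoxidation of the 1,1-disubstituted alkene from the α face, the β face being shielded by the axial C10 methyl, places the epoxide oxygen α on C9 and leaves C11 β, which is the C9 configuration of the target.

**Step 8**
Reactants: 11 9α,11-epoxide
Product: 12 9-vinyl-3β,9α-diol
Conditions: Me3SI (excess), n-BuLi, THF, −10 °C to rt
Reagents that add atoms: trimethylsulfonium iodide, C[S+](C)C.[I-]
Why: Corey–Chaykovsky-type one-carbon homologation of an epoxide to an allylic alcohol: the sulfonium ylide opens the epoxide at the CH2 terminus C11 by SN2, and the resulting sulfonium betaine is deprotonated to a new ylide that eliminates dimethyl sulfide across C11–C12, the C9–O bond and hence the C9 configuration being untouched.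

**Step 9**
Reactants: 12 9-vinyl-3β,9α-diol; 13 4-bromofuran-2(5H)-one
Product: 15 3β,9α-dihydroxy-labd-13-en-15,16-olide, via B-alkyl-9-BBN 14 (not isolated)
Conditions: 9-BBN-H (excess), THF, rt to 50 °C; then 13, Pd(dppf)Cl2 (cat.), Cs2CO3, DMF/H2O, rt; acidic work-up
Reagents that add atoms: none
Why: Anti-Markovnikov hydroboration of the vinyl group places boron on C12, and B-alkyl Suzuki–Miyaura coupling with the vinylogous acyl bromide 13 forms the C12–C13 bond and installs the complete butenolide without touching a stereocentre.

**Step 10**
Reactants: 15 3β,9α-dihydroxy-labd-13-en-15,16-olide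
Product: 16 3β-acetoxy-9α-hydroxy-labd-13-en-15,16-olide (target)
Conditions: Ac2O, pyridine, DMAP (cat.), CH2Cl2, rt
Reagents that add atoms: acetic anhydride, CC(=O)OC(C)=O
Why: DMAP-catalysed acylation is selective for the secondary equatorial 3β-hydroxyl, because the axial tertiary 9α-hydroxyl between C8 and the quaternary C10 is not acetylated under these conditions.

**Compound list**

1 | (R)-(−)-carvone, (5R)-2-methyl-5-(prop-1-en-2-yl)cyclohex-2-en-1-one | CC1=CC[C@H](CC1=O)C(C)=C | starting material
2 | carvone lithium enolate (cross-conjugated C1(OLi)=C6 dienolate) | [Li]OC1=C[C@@H](CC=C1C)C(C)=C | intermediate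
3 | trans-6-methylcarvone (methyl trans to isopropenyl; major epimer drawn) | C[C@H]1[C@@H](CC=C(C)C1=O)C(C)=C | intermediate
4 | 6-methylcarvone lithium enolate (C1(OLi)=C6, tetrasubstituted) | [Li]OC1=C(C)[C@@H](CC=C1C)C(C)=C | intermediate
5 | (5S,6S)-6-allyl-2,6-dimethyl-5-(prop-1-en-2-yl)cyclohex-2-en-1-one (allyl trans to isopropenyl) | C=CC[C@@]1(C)[C@@H](CC=C(C)C1=O)C(C)=C | intermediate
6 | 3-[(1S,6S)-1,3-dimethyl-2-oxo-6-(prop-1-en-2-yl)cyclohex-3-en-1-yl]propanal | O=CCC[C@@]1(C)[C@@H](CC=C(C)C1=O)C(C)=C | intermediate
7 | (4aS,6S,8aS)-6-hydroxy-2,5,5,8a-tetramethyl-4a,5,6,7,8,8a-hexahydronaphthalen-1(4H)-one (3β-OH, trans-fused, Δ7-9-one) | O[C@H]1CC[C@@]2(C)[C@@H](CC=C(C)C2=O)C1(C)C | intermediate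
8 | 8β-methyl epimer of ketone 9 (kinetic hydrogenation product, axial C8 methyl) | O[C@H]1CC[C@@]2(C)[C@@H](CC[C@H](C)C2=O)C1(C)C | intermediate
9 | (2R,4aS,6S,8aS)-6-hydroxy-2,5,5,8a-tetramethyloctahydronaphthalen-1(2H)-one (3β-OH, 8α-methyl, 9-ketone) | O[C@H]1CC[C@@]2(C)[C@@H](CC[C@@H](C)C2=O)C1(C)C | intermediate
10 | 3β-hydroxy-4,4,8α,10β-tetramethyl-9-methylene-trans-decalin | O[C@H]1CC[C@@]2(C)[C@@H](CC[C@@H](C)C2=C)C1(C)C | intermediate
11 | 9α,11-epoxide of 10 (spiro-oxirane on C9, oxygen α, CH2 β) | O[C@H]1CC[C@@]2(C)[C@@H](CC[C@@H](C)[C@]23CO3)C1(C)C | intermediate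
12 | 9β-vinyl-4,4,8α,10β-tetramethyl-trans-decalin-3β,9α-diol | O[C@H]1CC[C@@]2(C)[C@@H](CC[C@@H](C)[C@]2(O)C=C)C1(C)C | intermediate
13 | 4-bromofuran-2(5H)-one | BrC1=CC(=O)OC1 | starting material
14 | B-alkyl-9-BBN: 9-[2-(3β,9α-dihydroxy-decalin-9-yl)ethyl]-9-borabicyclo[3.3.1]nonane (drawn with free hydroxyls) | O[C@H]1CC[C@@]2(C)[C@@H](CC[C@@H](C)[C@]2(O)CCB2C3CCCC2CCC3)C1(C)C | intermediate
15 | 3β,9α-dihydroxy-labd-13-en-15,16-olide (C8 methyl α; β-substituted butenolide, C15 carbonyl) | O[C@H]1CC[C@@]2(C)[C@@H](CC[C@@H](C)[C@]2(O)CCC2=CC(=O)OC2)C1(C)C | intermediate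
16 | 3β-acetoxy-9α-hydroxy-labd-13-en-15,16-olide (C8 methyl α; CNP0578261.2) | CC(=O)O[C@H]1CC[C@@]2(C)[C@@H](CC[C@@H](C)[C@]2(O)CCC2=CC(=O)OC2)C1(C)C | target

**Step count.** Total: 10 steps. Longest linear sequence: 10 steps, from 1 to 16; 13 is used as purchased.

**Steps most likely to fail**

Step 4. The tertiary C4 radical may be reduced to an isopropyl group before it cyclises. The 3-alkoxy radical may also fragment back by β-scission faster than it is reduced, and the facial selectivity at C3 may be modest. The fallback sets out from 6 and returns at 7. It changes the acceptor and moves C3 stereocontrol to a hydride reduction. Condensation of 6 with NH2OH·HCl/pyridine should give the aldoxime F1, and dehydration with Ac2O should give the nitrile F2. Under the same Fe(acac)3/PhSiH3 conditions the C4 radical should add 6-exo to the nitrile carbon (known HAT cyclisation onto nitriles) to give the cyclic imine F3 (not isolated). Acidic work-up should hydrolyse F3 to the 3,9-dione F4. NaBH4 in MeOH/CH2Cl2 at −78 °C should then reduce the saturated C3 ketone in preference to the hindered conjugated C9 ketone. Hydride should arrive from the α face, away from the axial 4β and 10β methyls, giving the 3β-alcohol 7.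

Step 8. SN2 attack of the ylide on the C11 methylene may be too slow, because C9 is fully substituted and the axial C10 methyl lies near the approach path. The epoxide could then survive or rearrange. The fallback sets out from 10 and returns at 12, and avoids substitution at C11. Dihydroxylation of 10 with OsO4 (cat.)/NMO from the α face should give the 3β,9α,11-triol F5. Oxidation of the primary alcohol alone with TEMPO (cat.)/NCS in buffered CH2Cl2 should give the α-hydroxy aldehyde F6. Wittig methylenation of F6 with Ph3P=CH2 should give 12.

Step 9. Transmetalation of the B-alkyl borane next to the congested carbinol may be slow. Aqueous base could then destroy bromobutenolide 13 by addition–elimination, or the borane could protodeboronate. The fallback sets out from 12 (through the same borane 14) and returns at 15, using a base-stable electrophile. Coupling of 14 with 3-bromofuran (Pd(dppf)Cl2, K3PO4, DMF/H2O, 50 °C) should give the 3-substituted furan F7. Photo-oxygenation with singlet oxygen (O2, rose bengal, i-Pr2NEt, CH2Cl2, −78 °C) should give the β-substituted γ-hydroxybutenolide F8, because the base removes the less hindered proton of the endoperoxide. NaBH4 reduction and acidic work-up should then give 15.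

**Further compounds**

F1 | step 4 | aldoxime of keto aldehyde 6 | ON=CCC[C@@]1(C)[C@@H](CC=C(C)C1=O)C(C)=C
F2 | step 4 | 3-[(1S,6S)-1,3-dimethyl-2-oxo-6-(prop-1-en-2-yl)cyclohex-3-en-1-yl]propanenitrile | N#CCC[C@@]1(C)[C@@H](CC=C(C)C1=O)C(C)=C
F3 | step 4 | cyclic 3-imine of dione F4 (not isolated) | N=C1CC[C@@]2(C)[C@@H](CC=C(C)C2=O)C1(C)C
F4 | step 4 | 4,4,8,10β-tetramethyl-trans-decal-7-ene-3,9-dione | O=C1CC[C@@]2(C)[C@@H](CC=C(C)C2=O)C1(C)C
F5 | step 8 | 9β-(hydroxymethyl)-4,4,8α,10β-tetramethyl-trans-decalin-3β,9α-diol | O[C@H]1CC[C@@]2(C)[C@@H](CC[C@@H](C)[C@]2(O)CO)C1(C)C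
F6 | step 8 | 3β,9α-dihydroxy-4,4,8α,10β-tetramethyl-trans-decalin-9β-carbaldehyde | O[C@H]1CC[C@@]2(C)[C@@H](CC[C@@H](C)[C@]2(O)C=O)C1(C)C
F7 | step 9 | 9β-[2-(furan-3-yl)ethyl]-4,4,8α,10β-tetramethyl-trans-decalin-3β,9α-diol | O[C@H]1CC[C@@]2(C)[C@@H](CC[C@@H](C)[C@]2(O)CCc2ccoc2)C1(C)C
F8 | step 9 | 16-hydroxy derivative of 15 (γ-hydroxybutenolide) | O[C@H]1CC[C@@]2(C)[C@@H](CC[C@@H](C)[C@]2(O)CCC2=CC(=O)OC2O)C1(C)C
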